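**Plan** (drimane numbering: ring A = C1–C5 and C10; ring B = C5–C10; C11 = CH2O on C9; C12 = exocyclic CH2 on C8)
1. Cut the C11–O aryl ether (Mitsunobu reaction), then take the C6=C7–C8=C12 diene back to a C8 ketone (Wittig reaction, dehydrogenation) and to a protected C8 alcohol.
2. Cut C3–C4 and C5–C10 together. In ring A these two bonds lie opposite one another, C5–C10 is also the fusion bond to ring B, and C3 carries oxygen; so C4=C5 is a dienophile, C10=C1–C2=C3–O an oxygenated diene, and C6–C9 of ring B the four-atom tether of an intramolecular Diels–Alder reaction of an open-chain 1,7,9-decatriene.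
3. Helpers: one C4 methyl is carried as CHO (activation, later reduced to CH3); the C1=C2 alkene of the adduct is hydrogenated; C8 is carried as a benzyl ether.
4. Forward: an Evans syn-aldol reaction joins C8–C9, alkyne carboalumination builds the (E)-C10=C1 alkene, cross-metathesis gives the (E)-enal, and the cycloaddition then closes ring B and ring A in one operation.
5. Stereochemistry: C9 (and the temporary C8 centre) from the auxiliary; C10, C5 and C3 from olefin geometry and an endo chair transition state steered by C8/C9; C8 is erased later.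

Key step: step 9

Remark: compounds 1, 2, 4, 11, 15 and 29 are taken as commercial; the silyl dienol ether 18 is assumed to form mainly as the 1E isomer, and a minor 1Z isomer is assumed not to cycloadd.

**Step 1**
Reactants: 1 3-(benzyloxy)propanoic acid; 2 (S)-4-benzyloxazolidin-2-one
Product: 3 N-acyl oxazolidinone
Conditions: DCC, DMAP (cat.), CH2Cl2, 0 → 23 °C
Reagents that add atoms: none
Why: Steglich-type carbodiimide coupling acylates the oxazolidinone nitrogen and attaches the auxiliary to the three-carbon unit that becomes C10, C9 and C11; no stereocenter is formed.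

**Step 2**
Reactants: 3 N-acyl oxazolidinone; 4 pent-4-enal
Product: 6 syn-aldol adduct, via boron enolate 5 (not isolated)
Conditions: Bu2BOTf, i-Pr2NEt, CH2Cl2, −78 → 0 °C; then 4, −78 → 0 °C; then H2O2, MeOH, pH 7 buffer, 0 °C
Reagents that add atoms: none
Why: Evans syn-aldol reaction: the (Z)-boron enolate adds through a closed chair transition state on the face away from the auxiliary benzyl group, which should give the 2,3-syn adduct with C9 (S) and C8 (R).

**Step 3**
Reactants: 6 syn-aldol adduct
Product: 7 bis-benzyl ether imide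
Conditions: BnOC(=NH)CCl3, TfOH (cat.), CH2Cl2–cyclohexane, 0 → 23 °C
Reagents that add atoms: benzyl 2,2,2-trichloroacetimidate, N=C(OCc1ccccc1)C(Cl)(Cl)Cl
Why: acid-catalysed O-benzylation with the trichloroacetimidate protects the C8 hydroxyl without base, so retro-aldol cleavage and epimerisation of the β-hydroxy imide are avoided.

**Step 4**
Reactants: 7 bis-benzyl ether imide
Product: 8 primary alcohol
Conditions: LiBH4, MeOH (1 equiv), THF, 0 °C
Reagents that add atoms: none
Why: reductive cleavage of the N-acyl oxazolidinone with LiBH4 releases the auxiliary and gives the primary alcohol at C10 without touching the benzyl ethers or the stereocenters.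

**Step 5**
Reactants: 8 primary alcohol
Product: 10 terminal alkyne, via aldehyde 9 (not isolated)
Conditions: DMP, CH2Cl2, 0 → 23 °C; filtration, concentration; then dimethyl (1-diazo-2-oxopropyl)phosphonate, K2CO3, MeOH, 0 → 23 °C
Reagents that add atoms: dimethyl (1-diazo-2-oxopropyl)phosphonate, CC(=O)C(=[N+]=[N-])P(=O)(OC)OC
Why: Dess–Martin oxidation followed by Ohira–Bestmann (Seyferth–Gilbert) homologation of the crude aldehyde under mild carbonate conditions gives the C10≡C1 alkyne and should leave the α-stereocenter C9 intact.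

**Step 6**
Reactants: 10 terminal alkyne; 11 oxirane
Product: 14 (E)-homoallylic alcohol, via alkenylalane 12 (not isolated), via lithium alanate 13 (not isolated)
Conditions: AlMe3, Cp2ZrCl2 (0.25 equiv), CH2Cl2, 0 → 23 °C; then n-BuLi, THF–hexane, −78 °C; then 11, −78 → 0 °C
Reagents that add atoms: trimethylaluminium, C[Al](C)C
Why: Negishi carboalumination adds CH3 and Al syn across the alkyne with the methyl on the internal carbon, and the derived alanate opens oxirane with retention, so the (E)-trisubstituted C10=C1 alkene (methyl cis to C2) and the C2–C3 unit are set in one flask.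

**Step 7**
Reactants: 14 (E)-homoallylic alcohol; 15 methacrolein
Product: 16 (E)-enal alcohol
Conditions: second-generation Hoveyda–Grubbs catalyst (5 mol %), CH2Cl2, 40 °C
Reagents that add atoms: none
Why: olefin cross-metathesis of the terminal alkene with methacrolein should give the (E)-2-methylenal selectively and leave the trisubstituted alkene untouched.

**Step 8**
Reactants: 16 (E)-enal alcohol
Product: 18 silyl dienol ether trienal, via dialdehyde 17 (not isolated)
Conditions: DMP, CH2Cl2, 0 °C; filtration through Celite, concentration at 0 °C; then TBSOTf (1.05 equiv), Et3N, CH2Cl2, −78 °C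
Reagents that add atoms: tert-butyldimethylsilyl triflate, CC(C)(C)[Si](C)(C)OS(=O)(=O)C(F)(F)F
Why: Dess–Martin oxidation gives the β,γ-unsaturated aldehyde, whose doubly activated α-CH2 should be enolised by TBSOTf/Et3N much faster than the conjugated enal undergoes γ-deprotonation, so soft enolisation should give the (1E)-silyl dienol ether with the C10=C1 geometry retained.

**Step 9**
Reactants: 18 silyl dienol ether trienal
Product: 19 trans-decalin aldehyde
Conditions: PhMe (0.005 M), BHT (cat.), 110 °C, sealed tube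
Reagents that add atoms: none
Why: Thermal normal-demand type 1 intramolecular Diels–Alder reaction in which the (1E)-silyloxydiene C10=C1–C2=C3 and the (E)-2-methylenal C4=C5 are polarity-matched, so a concerted, asynchronous [4+2] addition with the C5–C10 bond leading is expected; the closest known reaction type is the thermal cyclisation of terminally activated deca-2,7,9-trienals and the Diels–Alder reaction of 1-silyloxydienes with 2-methylenals. Ring B closes through the four-atom tether C6–C9 as a six-membered ring in the fused mode (C5–C10 is the fusion bond), and ring A is the cyclohexene made by the cycloaddition itself (C3–C4 and C5–C10). C10 (methyl inside, tether outside on the E-alkene) and C3 (OTBS outside on the 1E-enol ether) are fixed suprafacially by the diene geometry, which puts the C3 oxygen trans to the angular methyl; C5 and the temporary C4 centre follow from the (E)-enal reacting with CHO endo, which gives the trans ring fusion. The absolute sense comes from C9 and C8: only the chair-like tether with CH2OBn and OBn both equatorial avoids a 1,3-diaxial clash between the C8 oxygen and the inside methyl on C10, and this exposes one diene face. The step needs endo (trans-fused) over exo (cis-fused) selectivity and facial selectivity; the first should be secured by the CHO-endo preference reinforced by the exo position of the C4 methyl, the second by the syn C8/C9 pair.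

**Step 10**
Reactants: 19 trans-decalin aldehyde
Product: 21 gem-dimethyl cyclohexene, via N-silyl hydrazone 20 (not isolated)
Conditions: TBSNHNHTBS, Sc(OTf)3 (cat.), CH2Cl2, 23 °C; then KOt-Bu, t-BuOH, DMSO, 23 °C
Reagents that add atoms: none
Why: Wolff–Kishner reduction by way of the N-silyl hydrazone turns the neopentyl CHO, which has served as activating group, into the second methyl on C4 at room temperature without disturbing the silyl and benzyl ethers.

**Step 11**
Reactants: 21 gem-dimethyl cyclohexene
Product: 22 saturated 8,11-diol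
Conditions: H2 (1 atm), Pd(OH)2/C, EtOAc, 23 °C
Reagents that add atoms: none
Why: heterogeneous hydrogenation saturates the cis-disubstituted C1=C2 alkene and hydrogenolyses both benzyl ethers in one operation, while the TBS ether and all stereocenters should be unaffected.

**Step 12**
Reactants: 22 saturated 8,11-diol
Product: 23 C11 silyl ether
Conditions: TBSCl (1.05 equiv), imidazole, CH2Cl2, 0 °C
Reagents that add atoms: tert-butyldimethylsilyl chloride, CC(C)(C)[Si](C)(C)Cl
Why: the primary C11 hydroxyl is silylated much faster than the secondary C8 hydroxyl, which leaves C8–OH free for oxidation.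

**Step 13**
Reactants: 23 C11 silyl ether
Product: 24 C8 ketone
Conditions: DMP, CH2Cl2, 23 °C
Reagents that add atoms: none
Why: Dess–Martin oxidation of the secondary alcohol gives the C8 ketone under neutral conditions and removes the C8 stereocenter, which served only to steer the cycloaddition.

**Step 14**
Reactants: 24 C8 ketone
Product: 26 enone, via lithium enolate 25 (not isolated)
Conditions: LiN(i-Pr)2, THF, −78 °C; then PhS(Cl)=N-t-Bu, −78 °C
Reagents that add atoms: none
Why: kinetic deprotonation at the unhindered C7 methylene and Mukaiyama dehydrogenation of the enolate with the sulfinimidoyl chloride (attack at sulfur, then syn-elimination) should give the C6=C7 enone regioselectively.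

**Step 15**
Reactants: 26 enone
Product: 27 bis-silyl diene
Conditions: Ph3PCH3Br, KOt-Bu, THF, 0 → 23 °C
Reagents that add atoms: methyltriphenylphosphonium bromide, C[P+](c1ccccc1)(c1ccccc1)c1ccccc1.[Br-]
Why: Wittig methylenation of the enone carbonyl gives the exocyclic C8=C12 alkene and with it the s-trans 1,3-diene of ring B.

**Step 16**
Reactants: 27 bis-silyl diene
Product: 28 diene diol
Conditions: Bu4NF, THF, 23 → 50 °C
Reagents that add atoms: none
Why: fluoride cleaves both silyl ethers, the hindered axial C3 ether on warming, and the diene should be inert to these conditions.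

**Step 17**
Reactants: 28 diene diol; 29 umbelliferone
Product: 30 target CNP0259618.3
Conditions: PPh3, DIAD, THF, 0 → 23 °C
Reagents that add atoms: none
Why: Mitsunobu etherification with the acidic phenol should take place at the primary C11 hydroxyl only, because the axial C3 hydroxyl next to the gem-dimethyl group is too hindered to form a reactive oxyphosphonium ion; no stereocenter is involved.

**Compound list**
1 | 3-(benzyloxy)propanoic acid | O=C(O)CCOCc1ccccc1 | starting material
2 | (S)-4-benzyloxazolidin-2-one | O=C1N[C@@H](Cc2ccccc2)CO1 | starting material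
3 | (S)-4-benzyl-3-[3-(benzyloxy)propanoyl]oxazolidin-2-one | O=C(CCOCc1ccccc1)N1[C@@H](Cc2ccccc2)COC1=O | intermediate
4 | pent-4-enal | C=CCCC=O | starting material
5 | (Z)-dibutylboron enolate of 3 | CCCCB(CCCC)O/C(=C\COCc1ccccc1)N1[C@@H](Cc2ccccc2)COC1=O | intermediate
6 | (S)-4-benzyl-3-[(2S,3R)-2-[(benzyloxy)methyl]-3-hydroxyhept-6-enoyl]oxazolidin-2-one | C=CCC[C@@H](O)[C@H](COCc1ccccc1)C(=O)N1[C@@H](Cc2ccccc2)COC1=O | intermediate
7 | (S)-4-benzyl-3-[(2S,3R)-3-(benzyloxy)-2-[(benzyloxy)methyl]hept-6-enoyl]oxazolidin-2-one | C=CCC[C@@H](OCc1ccccc1)[C@H](COCc1ccccc1)C(=O)N1[C@@H](Cc2ccccc2)COC1=O | intermediate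
8 | (2S,3R)-3-(benzyloxy)-2-[(benzyloxy)methyl]hept-6-en-1-ol | C=CCC[C@@H](OCc1ccccc1)[C@H](COCc1ccccc1)CO | intermediate
9 | (2S,3R)-3-(benzyloxy)-2-[(benzyloxy)methyl]hept-6-enal | C=CCC[C@@H](OCc1ccccc1)[C@H](COCc1ccccc1)C=O | intermediate
10 | (5R,6S)-5-(benzyloxy)-6-[(benzyloxy)methyl]oct-1-en-7-yne | C=CCC[C@@H](OCc1ccccc1)[C@H](COCc1ccccc1)C#C | intermediate
11 | oxirane | C1CO1 | starting material
12 | (E)-alkenyl(dimethyl)alane from 10 (CH3 on C10, Al on C1) | C=CCC[C@@H](OCc1ccccc1)[C@H](COCc1ccccc1)/C(C)=C/[Al](C)C | intermediate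
13 | lithium (E)-alkenyl(butyl)dimethylalanate from 12 | [Li+].C=CCC[C@@H](OCc1ccccc1)[C@H](COCc1ccccc1)/C(C)=C/[Al-](C)(C)CCCC | intermediate
14 | (3E,5S,6R)-6-(benzyloxy)-5-[(benzyloxy)methyl]-4-methyldeca-3,9-dien-1-ol | C=CCC[C@@H](OCc1ccccc1)[C@H](COCc1ccccc1)/C(C)=C/CCO | intermediate
15 | methacrolein (2-methylprop-2-enal) | C=C(C)C=O | starting material
16 | (2E,6R,7S,8E)-6-(benzyloxy)-7-[(benzyloxy)methyl]-11-hydroxy-2,8-dimethylundeca-2,8-dienal | O=C/C(C)=C/CC[C@@H](OCc1ccccc1)[C@H](COCc1ccccc1)/C(C)=C/CCO | intermediate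
17 | (2E,6R,7S,8E)-6-(benzyloxy)-7-[(benzyloxy)methyl]-2,8-dimethylundeca-2,8-dienedial | O=C/C(C)=C/CC[C@@H](OCc1ccccc1)[C@H](COCc1ccccc1)/C(C)=C/CC=O | intermediate
18 | (2E,6R,7S,8E,10E)-6-(benzyloxy)-7-[(benzyloxy)methyl]-11-[(tert-butyldimethylsilyl)oxy]-2,8-dimethylundeca-2,8,10-trienal | O=C/C(C)=C/CC[C@@H](OCc1ccccc1)[C@H](COCc1ccccc1)/C(C)=C/C=C/O[Si](C)(C)C(C)(C)C | intermediate
19 | trans-decalin Diels–Alder adduct (drimane numbering): C1=C2, 3α-OTBS, 4α-CHO, 4β-CH3, 5α-H, 8α-OBn, 9β-CH2OBn (9α-H), 10β-CH3 | c1ccccc1CO[C@@H]1CC[C@H]2[C@](C)(C=O)[C@H](O[Si](C)(C)C(C)(C)C)C=C[C@]2(C)[C@H]1COCc1ccccc1 | intermediate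
20 | N-(tert-butyldimethylsilyl)hydrazone of 19 | c1ccccc1CO[C@@H]1CC[C@H]2[C@](C)(C=NN[Si](C)(C)C(C)(C)C)[C@H](O[Si](C)(C)C(C)(C)C)C=C[C@]2(C)[C@H]1COCc1ccccc1 | intermediate
21 | 8α,11-bis(benzyloxy)-3α-[(tert-butyldimethylsilyl)oxy]drim-1-ene (4,4-dimethyl, 5α-H, 9α-H, 10β-CH3) | c1ccccc1CO[C@@H]1CC[C@H]2C(C)(C)[C@H](O[Si](C)(C)C(C)(C)C)C=C[C@]2(C)[C@H]1COCc1ccccc1 | intermediate
22 | 3α-[(tert-butyldimethylsilyl)oxy]drimane-8α,11-diol | O[C@@H]1CC[C@H]2C(C)(C)[C@H](O[Si](C)(C)C(C)(C)C)CC[C@]2(C)[C@H]1CO | intermediate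
23 | 3α,11-bis[(tert-butyldimethylsilyl)oxy]driman-8α-ol | O[C@@H]1CC[C@H]2C(C)(C)[C@H](O[Si](C)(C)C(C)(C)C)CC[C@]2(C)[C@H]1CO[Si](C)(C)C(C)(C)C | intermediate
24 | 3α,11-bis[(tert-butyldimethylsilyl)oxy]-12-nordriman-8-one | O=C1CC[C@H]2C(C)(C)[C@H](O[Si](C)(C)C(C)(C)C)CC[C@]2(C)[C@H]1CO[Si](C)(C)C(C)(C)C | intermediate
25 | lithium 7-en-8-olate of 24 (kinetic enolate) | [Li]OC1=CC[C@H]2C(C)(C)[C@H](O[Si](C)(C)C(C)(C)C)CC[C@]2(C)[C@H]1CO[Si](C)(C)C(C)(C)C | intermediate
26 | 3α,11-bis[(tert-butyldimethylsilyl)oxy]-12-nordrim-6-en-8-one | O=C1C=C[C@H]2C(C)(C)[C@H](O[Si](C)(C)C(C)(C)C)CC[C@]2(C)[C@H]1CO[Si](C)(C)C(C)(C)C | intermediate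
27 | 3α,11-bis[(tert-butyldimethylsilyl)oxy]drima-6,8(12)-diene | C=C1C=C[C@H]2C(C)(C)[C@H](O[Si](C)(C)C(C)(C)C)CC[C@]2(C)[C@H]1CO[Si](C)(C)C(C)(C)C | intermediate
28 | drima-6,8(12)-diene-3α,11-diol | C=C1C=C[C@H]2C(C)(C)[C@H](O)CC[C@]2(C)[C@H]1CO | intermediate
29 | umbelliferone (7-hydroxy-2H-chromen-2-one) | O=c1ccc2ccc(O)cc2o1 | starting material
30 | 7-{[(1S,4aR,6R,8aS)-6-hydroxy-5,5,8a-trimethyl-2-methylidene-1,2,4a,5,6,7,8,8a-octahydronaphthalen-1-yl]methoxy}-2H-chromen-2-one (CNP0259618.3) | C=C1C=C[C@H]2C(C)(C)[C@H](O)CC[C@]2(C)[C@H]1COc1ccc2ccc(=O)oc2c1 | target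

**Step count and risks**
Total steps: 17. Longest linear sequence: 17 steps (from 1 and 2 to 30).

Steps most likely to fail:

1. Step 8. What may go wrong: competing O-silylation and γ-deprotonation at the conjugated enal, migration of the C10=C1 double bond into conjugation before the enolate is trapped, and incomplete 1E selectivity. Fallback (sets out from 14, returns at 19): the activating group is carried as an ester, which cannot be enolised under these conditions. Cross-metathesis of 14 with methyl methacrylate would give the (E)-enoate alcohol F1. Dess–Martin oxidation would give the aldehyde F2, and TBSOTf/Et3N the silyl dienol ether ester F3. Thermal intramolecular Diels–Alder reaction (PhMe, 150 °C) should give the ester adduct F4. LiAlH4 reduction to the neopentyl alcohol F5 and Dess–Martin oxidation would return aldehyde 19.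

2. Step 9. What may go wrong: slow cycloaddition at the two hindered termini, erosion of endo/exo selectivity at 110 °C, and loss of the silyl enol ether by adventitious hydrolysis. Fallback (sets out from 16, returns at 21): a diene that tolerates Lewis acid is used so the cycloaddition can be catalysed at low temperature. Oxidation of 16 to 17 as before, then Ac2O/Et3N/DMAP (to which the conjugated enal is inert) would give the dienyl acetate F6. Me2AlCl in CH2Cl2 at −78 °C should give the acetoxy aldehyde adduct F7 with higher endo selectivity. The N-silyl hydrazone Wolff–Kishner protocol, whose basic medium (KOt-Bu, t-BuOH, DMSO) also cleaves the acetate, would give the allylic alcohol F8, and TBSOTf/2,6-lutidine would return 21.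

3. Step 17. What may go wrong: elimination of the activated oxyphosphonium ion toward the allylic C9–H, or sluggish displacement at the β-branched primary carbon. Fallback (sets out from 28, returns at 30): a Williamson-type alkylation replaces the redox condensation. Selective mesylation of the primary hydroxyl (MsCl, Et3N, CH2Cl2, −20 °C) would give the mesylate F9, and displacement with the caesium phenoxide of 29 (Cs2CO3, DMF, 50 °C) would give 30.

**Further compounds**
F1 | step 8 | methyl (2E,6R,7S,8E)-6-(benzyloxy)-7-[(benzyloxy)methyl]-11-hydroxy-2,8-dimethylundeca-2,8-dienoate | COC(=O)/C(C)=C/CC[C@@H](OCc1ccccc1)[C@H](COCc1ccccc1)/C(C)=C/CCO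
F2 | step 8 | methyl (2E,6R,7S,8E)-6-(benzyloxy)-7-[(benzyloxy)methyl]-2,8-dimethyl-11-oxoundeca-2,8-dienoate | COC(=O)/C(C)=C/CC[C@@H](OCc1ccccc1)[C@H](COCc1ccccc1)/C(C)=C/CC=O
F3 | step 8 | methyl (2E,6R,7S,8E,10E)-6-(benzyloxy)-7-[(benzyloxy)methyl]-11-[(tert-butyldimethylsilyl)oxy]-2,8-dimethylundeca-2,8,10-trienoate | COC(=O)/C(C)=C/CC[C@@H](OCc1ccccc1)[C@H](COCc1ccccc1)/C(C)=C/C=C/O[Si](C)(C)C(C)(C)C
F4 | step 8 | methyl ester analogue of 19 (4α-CO2CH3 in place of 4α-CHO) | c1ccccc1CO[C@@H]1CC[C@H]2[C@](C)(C(=O)OC)[C@H](O[Si](C)(C)C(C)(C)C)C=C[C@]2(C)[C@H]1COCc1ccccc1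
F5 | step 8 | primary alcohol analogue of 19 (4α-CH2OH in place of 4α-CHO) | c1ccccc1CO[C@@H]1CC[C@H]2[C@](C)(CO)[C@H](O[Si](C)(C)C(C)(C)C)C=C[C@]2(C)[C@H]1COCc1ccccc1
F6 | step 9 | (1E,3E,5S,6R,9E)-6-(benzyloxy)-5-[(benzyloxy)methyl]-4,10-dimethyl-11-oxoundeca-1,3,9-trien-1-yl acetate | O=C/C(C)=C/CC[C@@H](OCc1ccccc1)[C@H](COCc1ccccc1)/C(C)=C/C=C/OC(C)=O
F7 | step 9 | acetate analogue of 19 (3α-OAc in place of 3α-OTBS) | c1ccccc1CO[C@@H]1CC[C@H]2[C@](C)(C=O)[C@H](OC(C)=O)C=C[C@]2(C)[C@H]1COCc1ccccc1
F8 | step 9 | 8α,11-bis(benzyloxy)drim-1-en-3α-ol | c1ccccc1CO[C@@H]1CC[C@H]2C(C)(C)[C@H](O)C=C[C@]2(C)[C@H]1COCc1ccccc1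
F9 | step 17 | 3α-hydroxydrima-6,8(12)-dien-11-yl methanesulfonate | C=C1C=C[C@H]2C(C)(C)[C@H](O)CC[C@]2(C)[C@H]1COS(C)(=O)=O
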